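The pitfall is to read a slowing fall of J as a sign that a larger charge of L must carry the reaction further.

the same everywhere: J 0.050 M
- midnight: X 0.055 M; L 0.053 M; run made earlier
- winter: X 0.055 M; L 0.060 M; run made earlier
- dawn: X 0.055 M; L 0.055 M; run made earlier
- maple: X 0.0550 M; L 0.0500 M; time 15 h
- cedar: X 0.0550 M; L 0.0750 M; time 15 h

| run | time / h | J / % | D / % |
|---|---|---|---|
| midnight | 0.667 | 92.1 | 0 |
| midnight | 2.00 | 79.1 | 2.8 |
| midnight | 4.00 | 66.1 | 7.3 |
| midnight | 5.00 | 60.5 | 9.9 |
| midnight | 8.00 | 50.7 | 16.4 |
| winter | 0.667 | 92.3 | 0.4 |
| winter | 1.00 | 88.9 | 0.7 |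
| winter | 2.00 | 80.2 | 2.1 |
| winter | 4.00 | 66.8 | 8.1 |
| winter | 8.00 | 50.7 | 16.7 |
| dawn | 0.667 | 92.5 | 0 |
| dawn | 1.00 | 88.3 | 1.0 |
| dawn | 2.00 | 80.1 | 2.0 |
| dawn | 4.00 | 65.8 | 6.8 |
| dawn | 8.00 | 51.2 | 16.0 |

(readings scatter by 0.5 percentage points)

1. part of the J that has reacted at the end, maple
2. part of the J that has reacted at the end, cedar
3. what raising the concentration of L from its lowest to its highest value here does to the part of the J that has reacted (changes below 5 percentage points count as none) (no change / it rises / it falls)



Two chemists dispute this, reckoning in fractions of the charge. The first reads the midnight run: J loses 0.114 /h of itself early and 0.0663 /h late. So, she says, a return is growing, L may hold it off, and cedar, with more L than any earlier run, should stand above maple.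

The second counts X. Each J takes one X to react and D takes one more, and X is charged below twice J, which makes it the limiting reagent of the double exchange. In the midnight run the fraction of X left, x, is 62.5% after 4.00 h and 40.3% after 8.00 h. She divides the late fall of J by the mean x of that stretch and gets 0.129 /h, the pace: the fractional loss of J per hour with X at its whole charge. The early stretch, treated alike, gives 0.133 /h. The pace holds while x falls, and J reads 50.7% and 50.7% at 0.053 M and 0.060 M of L, so she sees no effect of the amount of L over that narrow span, which says nothing on whether L takes part.

I side with her. Late x loses 0.110 /h of itself, which puts it at 18.6% at the end. With the mean 29.5% in place of the curve, the pace leaves J at 38.9%, so 61.1% has reacted, in both flasks.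

The forecast, on her side, gives 61.5% for maple and 61.5% for cedar, a little above my figure, and no change: “the reaction stalls as X runs out”.

The simulation gives 60.7% for maple, 61.0% for cedar and no change, a change of 0.26 percentage points.

    G + X ⇌ Q, settled at all times (K = 24.0 /M)
    L + G → E (k = 320 /M/h)
    Z + X ⇌ G + D (K = 1.10, k = 2.80 /M/h)
    J + X ⇌ G + Z (K = 0.820, k = 2.40 /M/h)

From maple's J of 52.3% at 7.50 h, the pace with the mean of X's 42.0% and 20.2% gives 38.7% at the end, against 39.3%; the backward run barely counts there. The first chemist gets her region in the neighbour charged with 0.14 M of X: the pace, with mean X counted in maple's charge, gives J 3.70%, but J stands at 11.3%, with L at 0% and G at 0.0130 M. Maple is not at rest: at the end the pace still takes 0.0261 /h of J, and ten times the time brings the reacted part to 67.5% in maple and 71.2% in cedar.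

(All runs are simulated with constants of no real substance, and the scatter is random.)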